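The starting complex trades a leaving ligand for the incoming ligand; the complex with one exchanged can then trade again or turn into its isomer, and I want as much of that middle complex as possible.

    starting complex + incoming ligand → leaving ligand + complex with one exchanged (k1 = 87 M⁻¹ s⁻¹)
    complex with one exchanged + incoming ligand ⇌ leaving ligand + complex with two exchanged (K2 = 3.2, k2 = 140 M⁻¹ s⁻¹)
    complex with one exchanged ⇌ isomer of the product (K3 = 0.50, k3 = 0.51 s⁻¹)

all flasks: starting complex 0.0020 M; leaving ligand 5.00 equiv

|  | incoming ligand | time | remark |
|---|---|---|---|
| beta | 1.05 equiv | 6.0 s | a closed flask charged with all of it at once and left for 6.0 s |
| gamma | 1.05 equiv (fed, over 4.80 s) | 6.0 s | all but incoming ligand at the start; incoming ligand goes in evenly over 4.80 s, the run ends at 6.0 s |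
| zeta | 1.05 equiv |  | one stirred flow tank at steady state, fed with the mixture as stated, mean residence time 18.0 s |
| delta | 1.05 equiv |  | a single well-mixed tank run continuously and read at steady state, 6.0 s in it on average |

- the set-up with the highest amount of complex with one exchanged at the outlet or at the end, in percent of the starting complex put in ("none" if the first two lie within 2 percentage points) (beta / gamma / zeta / delta / none)
- amount of complex with one exchanged at the outlet or at the end, in percent of the starting complex put in, beta
- amount of complex with one exchanged at the outlet or at the end, in percent of the starting complex put in, gamma
- amount of complex with one exchanged at the outlet or at the end, in percent of the starting complex put in, zeta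
- amount of complex with one exchanged at the outlet or at the end, in percent of the starting complex put in, delta

- the stated concentrations are those of everything mixed, before any reaction; amounts are the same in each set-up
- the feed brings no volume worth counting
- run time (beta): 6.0 s

I watch beta, the closed flask, first. In the first instants the first step has the flask to itself, with a forward half-life of 3.79 s for the starting complex at the ligand as charged. Once complex with one exchanged exists, the third step takes it faster than the first step consumes starting complex, with a forward half-life of 1.36 s. That step relaxes both ways in 0.654 s, short against 6.0 s, so for the end of beta, and not for the middle, I estimate the isomer at 0.50 per complex with one exchanged. The second step also takes it; at the charged amounts its way back is 0.438 s⁻¹ and its way forward 0.294 s⁻¹, which together give a relaxation time of 1.37 s, short against 6.0 s, so for the end of beta I estimate it as an equilibrium too.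

At the end of beta, second-order loss leaves 47.1% of the starting complex, and the second equilibrium gives 0.301 complex with two exchanged per complex with one exchanged. Dividing the converted amount among the three gives 29.4%. I treat gamma as beta with the ligand arriving late by half the dosing time on average: 59.9% stays, which gives 0.385 and 21.2%.

A tank needs the quantity I carry, the isomer ratio of a tank: isomer per complex with one exchanged at the outlet, equal to the forward constant of the third step times the residence time, over one plus that product divided by the equilibrium constant. For zeta it is 0.474, less than the equilibrium value. The Damköhler number of the first step is 3.13. Guessing 0.5 of starting complex left gives 36.7%, and going round once more gives 43.3%. The same balance on the second step gives 0.249, so zeta holds 32.9%. For delta the ratio is 0.430, with 58.3% left and 0.277, so delta holds 24.4%. My choice is zeta.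

The forecast gives 29.2% for beta, 22.8% for gamma, 33.5% for zeta and 22.8% for delta, and picks zeta: “Zeta leads beta by about 4 points, so it is best.” Its gamma lies above mine and its delta below mine.

The simulation gives 30.0% for beta, 22.9% for gamma, 33.5% for zeta and 22.8% for delta, so the choice is zeta.

In zeta the first step ran with incoming ligand standing at 8.29 × 10⁻⁴ M and starting complex at 8.70 × 10⁻⁴ M, while the third step left 15.9% of isomer beside 33.5% of complex with one exchanged, a read ratio of 0.475 against the carried 0.474. In delta the first step ran with incoming ligand at 0.00121 M, which by the tank balance leaves 61.3% of starting complex, and removing that and the 6.00% of complex with two exchanged, then dividing by one plus 0.430, gives 22.8% beside the 22.8% in the tank.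

The numbers of this flask were chosen freely; the result is computed.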